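Everything rests on building the acetyl-bearing trione ring (ring A) by a formal [4+2] annulation. Ring A is numbered C1 (ring C=O between acetyl-bearing C2 and the CMe2 carbon C6), C3 (enol carbon), C4 (bridge-bearing carbon) and C5. In one operation the enolate of methyl 2,2-dimethylacetoacetate (C4–C5–C6–C1) is C-acylated by diketene (C3, C2 and the acetyl group), forming C3–C4, and the resulting triketo ester closes by Claisen condensation, forming C1–C2. The step exploits the quaternary C6 of ring A, which allows only one enolate and blocks aldol closure. Two Mannich-base-mediated methylene couplings onto butyrylphloroglucinol then assemble the trimer.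

Key step: step 1

Remark: the target has no stereocentre; every trione ring is written in the 3,5-dihydroxy-2,4-dien-1-one enol tautomer used for the target, and the tautomers of each compound are treated as one compound.

Step 1
Reactants: 1 methyl 2,2-dimethyl-3-oxobutanoate; 2 diketene (4-methylideneoxetan-2-one)
Product: 4 acetylfilicinic acid (2-acetyl-3,5-dihydroxy-6,6-dimethylcyclohexa-2,4-dien-1-one), via triketo ester 3 (not isolated)
Conditions: LiN(iPr)2 (1.05 equiv), THF, −78 °C; 2 (1.1 equiv), −78 → −20 °C; KOtBu (2.2 equiv), 0 → 50 °C; then 1 M HCl
Reagents that add atoms: none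
Why: LiN(iPr)2 can enolize 1 only at the ketone methyl group (future C4), because the other α-carbon (C6) is quaternary, and this enolate attacks the lactone carbonyl of diketene (future C3), opening the four-membered ring to the enolate of triketo ester 3 (C3–C4 formed). After KOtBu is added, the doubly activated carbon of the new acetoacetyl unit (C2) attacks the methyl ester carbon (C1) and methoxide leaves (C1–C2 formed), so diketene serves as a two-carbon unit that is first electrophilic and then nucleophilic. The closest known reaction types are the C-acetoacetylation of enolates with diketene and the Claisen (Dieckmann) cyclization of 3,5,7-triketo esters to acylphloroglucinol-type triones. Ring A closes in a 6-exo-trig mode, favoured by the gem-dimethyl group. No stereocentre is formed. The step needs C- over O-acylation (lithium enolate in THF at low temperature; an enol ester formed by O-acylation can still pass to the C-acyl isomer in the basic second stage) and Claisen over aldol closure, which the quaternary C6 secures: the ester has no α-hydrogen, so it stays electrophilic and the resorcinol-forming aldol through that carbon is impossible, while the product leaves the equilibria as its dianion.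

Step 2
Reactants: 5 phloroglucinol (benzene-1,3,5-triol); 6 butanoyl chloride
Product: 7 1-(2,4,6-trihydroxyphenyl)butan-1-one (butyrylphloroglucinol)
Conditions: AlCl3 (3.5 equiv), PhNO2/CH2Cl2, 0 → 45 °C; ice/aq. HCl
Reagents that add atoms: none
Why: Friedel–Crafts acylation of the strongly activated phloroglucinol ring, in which the first acyl group, held as an AlCl3 chelate by the flanking hydroxyls, deactivates the ring so that monoacylation should dominate with one equivalent of 6.

Step 3
Reactants: 4 acetylfilicinic acid; 7 1-(2,4,6-trihydroxyphenyl)butan-1-one
Product: 9 2-acetyl-4-[(3-butanoyl-2,4,6-trihydroxyphenyl)methyl]-3,5-dihydroxy-6,6-dimethylcyclohexa-2,4-dien-1-one, via Mannich base 8 (not isolated)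
Conditions: 4, [Me2N=CH2]I (1.0 equiv), MeCN, 0 °C → rt; then 7 (3 equiv), NaOAc (2 equiv), 60 °C
Reagents that add atoms: N,N-dimethylmethylideneammonium iodide (Eschenmoser's salt), C=[N+](C)C.[I-]
Why: Mannich aminomethylation with the preformed iminium salt occurs at C4 of ring A, the only nucleophilic carbon of 4, and on warming the Mannich base 8 loses dimethylamine (retro-Michael, E1cB) to a transient 4-methylidene trione that is captured at a free aromatic carbon of 7 (conjugate Friedel–Crafts-type alkylation, then rearomatization), the threefold excess of 7 holding back a second alkylation.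

Step 4
Reactants: 10 1-(2,4,6-trihydroxyphenyl)propan-1-one (flopropione)
Product: 11 propionylfilicinic acid (3,5-dihydroxy-6,6-dimethyl-2-propanoylcyclohexa-2,4-dien-1-one)
Conditions: NaOMe (3 equiv), MeI (2.2 equiv), MeOH, 0 °C → rt; then 1 M HCl
Reagents that add atoms: iodomethane, CI
Why: Dearomative double C-methylation of the acylphloroglucinol phenolate (the classical route to acylfilicinic acids), in which the carbon methylated first is alkylated again and the resulting gem-dimethyl dienone is shielded from further alkylation as its vinylogous-acid anion, so that two equivalents of MeI should stop mainly at 11.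

Step 5
Reactants: 11 propionylfilicinic acid; 9 the methylene-bridged dimer from step 3
Product: 13 the target 2-acetyl-4-({3-butanoyl-5-[(2,6-dihydroxy-3,3-dimethyl-4-oxo-5-propanoylcyclohexa-1,5-dien-1-yl)methyl]-2,4,6-trihydroxyphenyl}methyl)-3,5-dihydroxy-6,6-dimethylcyclohexa-2,4-dien-1-one, via Mannich base 12 (not isolated)
Conditions: 11 (1.3 equiv), [Me2N=CH2]I (1.3 equiv), MeCN, 0 °C → rt; then 9 (1.0 equiv), NaOAc (2.6 equiv), 60 °C
Reagents that add atoms: N,N-dimethylmethylideneammonium iodide (Eschenmoser's salt), C=[N+](C)C.[I-]
Why: The same Mannich/retro-Michael/conjugate-alkylation sequence, in which 11 is aminomethylated at its single ring C–H and the methylidene trione released from 12 is captured by the one remaining aromatic C–H of 9, the only unsubstituted nucleophilic carbon left, while NaOAc buffers the released amine so that the existing bridge should not exchange.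

Compound list
1 | methyl 2,2-dimethyl-3-oxobutanoate | COC(=O)C(C)(C)C(C)=O | starting material
2 | diketene (4-methylideneoxetan-2-one) | C=C1CC(=O)O1 | starting material
3 | methyl 2,2-dimethyl-3,5,7-trioxooctanoate (present as its enolate) | COC(=O)C(C)(C)C(=O)CC(=O)CC(C)=O | intermediate
4 | acetylfilicinic acid (2-acetyl-3,5-dihydroxy-6,6-dimethylcyclohexa-2,4-dien-1-one) | CC(=O)C1=C(O)C=C(O)C(C)(C)C1=O | intermediate
5 | phloroglucinol (benzene-1,3,5-triol) | Oc1cc(O)cc(O)c1 | starting material
6 | butanoyl chloride | CCCC(Cl)=O | starting material
7 | 1-(2,4,6-trihydroxyphenyl)butan-1-one | CCCC(=O)c1c(O)cc(O)cc1O | intermediate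
8 | 2-acetyl-4-[(dimethylamino)methyl]-3,5-dihydroxy-6,6-dimethylcyclohexa-2,4-dien-1-one | CC(=O)C1=C(O)C(CN(C)C)=C(O)C(C)(C)C1=O | intermediate
9 | 2-acetyl-4-[(3-butanoyl-2,4,6-trihydroxyphenyl)methyl]-3,5-dihydroxy-6,6-dimethylcyclohexa-2,4-dien-1-one | CCCC(=O)c1c(O)c(CC2=C(O)C(C)(C)C(=O)C(C(C)=O)=C2O)c(O)cc1O | intermediate
10 | 1-(2,4,6-trihydroxyphenyl)propan-1-one (flopropione) | CCC(=O)c1c(O)cc(O)cc1O | starting material
11 | propionylfilicinic acid (3,5-dihydroxy-6,6-dimethyl-2-propanoylcyclohexa-2,4-dien-1-one) | CCC(=O)C1=C(O)C=C(O)C(C)(C)C1=O | intermediate
12 | 4-[(dimethylamino)methyl]-3,5-dihydroxy-6,6-dimethyl-2-propanoylcyclohexa-2,4-dien-1-one | CCC(=O)C1=C(O)C(CN(C)C)=C(O)C(C)(C)C1=O | intermediate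
13 | target: butyrylphloroglucinol carrying a CH2 bridge to C4 of acetylfilicinic acid at one free ring carbon and a CH2 bridge to C4 of propionylfilicinic acid at the other | CCCC(=O)c1c(O)c(CC2=C(O)C(C)(C)C(=O)C(C(C)=O)=C2O)c(O)c(CC2=C(O)C(C)(C)C(=O)C(C(=O)CC)=C2O)c1O | target

Total step count: 5
Longest linear sequence: 3 steps (step 1, step 3, step 5)

Steps most likely to fail

Step 1. The enolate may be acylated on oxygen, diketene may oligomerize under the anionic conditions, or the Claisen closure may stall while alkoxide cleaves the chain next to the quaternary carbon. The fallback sets out from 1 and comes back at 4, making the same two ring bonds in separate operations. The kinetic enolate of 1 (LiN(iPr)2, THF, −78 °C) is acetylated with N-methoxy-N-methylacetamide to give methyl 2,2-dimethyl-3,5-dioxohexanoate F1. F1 is closed by Dieckmann cyclization (KOtBu, THF) with loss of methanol to filicinic acid F2. F2, whose two ring CH2 groups are equivalent by symmetry, is C-acetylated with Ac2O and BF3·OEt2 to give 4.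

Step 5. The bridge already present may exchange by retro-Michael fragmentation and re-addition under the released amine, and the methylidene trione may be consumed by 11 set free through retro-Mannich reaction before the crowded aromatic carbon of 9 captures it. The fallback sets out from 9 and comes back at 13 with the roles of the partners reversed. 9 is aminomethylated at its last aromatic C–H with Eschenmoser's salt to give the isolated Mannich base of 9 F3. F3 is heated with 11 in dioxane without added base, so that an ortho-quinone methide forms on the aromatic ring and is captured by C4 of 11, giving 13 with loss of dimethylamine.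

Step 3. A second alkylation at the other free aromatic carbon of 7 and homo-coupling of the methylidene trione with 4 may compete with the wanted single bridging. The fallback sets out from 7 and comes back at 9. 7 is treated with one equivalent of Eschenmoser's salt and the purified mono-Mannich base 1-{3-[(dimethylamino)methyl]-2,4,6-trihydroxyphenyl}butan-1-one F4 is isolated, so that each central ring carries exactly one electrophilic carbon. F4 is heated with 4 in dioxane, and the ortho-quinone methide is captured by C4 of 4 to give 9 with loss of dimethylamine.

Further compounds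
F1 | step 1 | methyl 2,2-dimethyl-3,5-dioxohexanoate | COC(=O)C(C)(C)C(=O)CC(C)=O
F2 | step 1 | filicinic acid (5-hydroxy-6,6-dimethylcyclohex-4-ene-1,3-dione) | CC1(C)C(O)=CC(=O)CC1=O
F3 | step 5 | 2-acetyl-4-({3-butanoyl-5-[(dimethylamino)methyl]-2,4,6-trihydroxyphenyl}methyl)-3,5-dihydroxy-6,6-dimethylcyclohexa-2,4-dien-1-one | CCCC(=O)c1c(O)c(CC2=C(O)C(C)(C)C(=O)C(C(C)=O)=C2O)c(O)c(CN(C)C)c1O
F4 | step 3 | 1-{3-[(dimethylamino)methyl]-2,4,6-trihydroxyphenyl}butan-1-one | CCCC(=O)c1c(O)cc(O)c(CN(C)C)c1O
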